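## The problem

Atom labels used throughout: ring C1 (carbinol), C2H2, C3 (Cl), C4 (CH3, Br), C5H2, C6H2; side chain C7(=CH2)–C8H2–C9H(OH)–C10H=C11(CH3)2.

The target is a monocyclic bisabolane, (1R,3S,4S,9S). One cyclohexane is joined through C1–C7 to an eight-carbon dienol chain, so the difficulty lies in four stereocentres and in the C3–Cl/C4–Br pair, not in ring fusion. Without the chlorine the ring would have a mirror plane through C1 and C4. C1 is therefore stereogenic only because the arm C2–C3 differs from the arm C6–C5, and a reagent attacking a ready-made cyclohexanone at C1 cannot tell the arms apart.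

Bromine sits on the tertiary C4 and chlorine on the secondary C3, the reverse of what BrCl gives. In the chair that keeps the side chain equatorial, both C–X bonds are equatorial and the C4 methyl is axial. Every kinetic anti addition or ring opening on that chair ends diaxial instead, with the C3 substituent on the face of the C1–O bond and the C4 substituent on the face of C7.

The feature that opens the problem is this: the trans-diequatorial C3–Cl/C4–Br pair on the cyclohexane is the 1,2-interchange (dyotropic) isomer of the trans-diaxial C3–Br/C4–Cl adduct. That adduct is what a C3=C4 olefin gives by its natural Markovnikov, diaxial BrCl addition. Each halogen lies on the ring face where the natural adduct has it, but on the neighbouring carbon.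

C1 can thus control C3 and C4 through its equatorial side chain. C9 is insulated from the ring by the sp2 carbon C7 and needs its own reagent control. Several groups forbid rough treatment once the halogens are in:
- the tertiary bromide, prone to E1/E2 and to reductive 1,2-elimination with the vicinal chloride by Zn, Cr(II) or RLi;
- a chlorine that would be β to any C1 carbonyl precursor;
- a tertiary allylic C1–OH that can capture cationic character at C4 across the ring;
- the ionisable C9 allylic alcohol, which sits inside a 3-hydroxy-1,5-diene.

## Retrosynthesis

**16 ⇒ 15 (two O–Si bonds).** Only protecting groups are removed. The C1 oxygen must be blocked during halogenation, because a free hydroxyl would trap C4 transannularly. The bulky C9–OTBS group deactivates and screens C10=C11. The forward reaction has to cleave Si–O without base and without strong acid.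

**15 ⇒ 14 ⇒ 13 (C3–Cl and C4–Br).** Both carbon–halogen bonds and both ring halogen stereocentres are cut at once, back to the halogen-free olefin 13. The alternatives are cutting one C–X bond at a time or carrying the halogens from the start. Both require an equatorial C–Br bond at a tertiary carbon, which no kinetic reaction on this chair provides. 13 has two stereocentres fewer and no fragile group, so all organometallic chemistry can be done before it. The forward step must add BrCl to one olefin of three, on one face, in the natural sense (14). It must then interchange the two halogens thermally (15).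

**13 ⇒ 12 ⇒ 11 (O–Si; C3=C4).** The ring is opened at the olefin by a ring-closing-metathesis transform. This turns the hard-to-set ring stereocentre C1 into the carbinol carbon of the acyclic trienol 11. The three carbon substituents of that carbon (branched alkenyl, allyl, homomethallyl) are very different from one another. Cutting C1–C2 or C1–C6 of the intact ring would not remove the pseudo-symmetry. The forward reaction must close the six-membered ring in preference to four- and seven-membered alternatives.

**11 ⇒ 10 (C1–C2).** The allyl group is removed, leaving the α-branched enone 10. Of the three possible carbonyl additions at C1, this is the only one in which the ketone's two flanks differ strongly (sp2, branched versus primary alkyl). A chiral catalyst can then read the faces. The forward reaction is a catalyst-controlled 1,2-allylation on the Re face.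

**10 ⇒ 9 + 8 (C1–C7).** The chain is cut at the acyl–vinyl bond into vinyllithium 9 (from bromide 5) and Weinreb amide 8 (one step from acid 6). No stereocentre is formed, and both halves are small. The forward reaction must stop at the ketone.

**5 ⇒ 4 ⇒ 1 + 2 (C8–C9).** The homoallylic carbinol is cut to prenal 1 and 2,3-dibromopropene 2. Compound 2 serves as a CH2=C(–)–CH2(–) linchpin: its allylic end makes C8–C9 and its vinylic bromide later makes C1–C7. C9 is set in this bond formation by a chiral chromium catalyst, via silyl ether 3.

## Roads not taken

**Alternative 1:** the most obvious cut, C1–C7, with the halogens already in place. The forward key step adds 9 (as the organocerium) to (3S,4S)-4-bromo-3-chloro-4-methylcyclohexanone A1, giving carbinol A2, which needs only desilylation.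
- A1 carries chlorine β and bromine γ to the carbonyl. Enolisation therefore starts an E1cB loss of HCl followed by loss of HBr and aromatisation.
- A1 poses the same tertiary-Br/secondary-Cl problem as the target. Its ring has no conformational anchor, no handle for absolute control, and no strain to drive a halogen interchange.
- The facial selectivity of the addition on this flexible ketone would rest on small effects.
- The chosen plan never has a carbonyl at C1 while halogens are present.

**Alternative 2:** cut the C–X bonds one at a time. Hydroxyl-directed epoxidation of 12 gives epoxide A3, with oxygen cis to C1–OH. Chloride opening at C3 gives chlorohydrin A4, and C4–OH is then replaced by bromide with retention.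
- Opening at C3 from the face of the side chain is the non-diaxial mode of the favoured chair, and Lewis-acid activation would send chloride to C4.
- Directed epoxidation also competes at the allylic C7=CH2.
- The final substitution must pass through cationic C4. That cation is captured across the ring by the C1 oxygen, or axially by bromide to give the wrong epimer.
- Three to four steps of doubtful stereochemical outcome would replace one operation.

**Alternative 3:** cut C8–C9 last. A halogenated ring allylboronate A5 is joined to prenal 1 under chiral Brønsted acid catalysis to give A6, so that the union sets C9.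
- The idea is convergent and mild.
- However, A5 has to be made from an isopropenyl group in the presence of the tertiary bromide, without base or reducing metal. This adds several steps after halogenation.
- The ring halogens would still have to be installed by the same interchange.
- The chosen plan does all base- and metal-mediated chemistry before any C–X bond exists, and is shorter.

Key step: step 8

Remark: where the antipode of a chiral catalyst is not named (steps 1 and 5), the one that attacks the stated carbonyl face is meant.

## Steps

Step 1
Reactants: 1 3-methylbut-2-enal (prenal); 2 2,3-dibromoprop-1-ene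
Product: 4 (4S)-2-bromo-6-methylhepta-1,5-dien-4-ol, via trimethylsilyl ether 3 (not isolated)
Conditions: CrBr3 (10 mol %), chiral oxazoline–sulfonamide ligand (11 mol %), Et3N, Co phthalocyanine (1 mol %), Mn, Me3SiCl, THF, 0 °C to rt; then K2CO3 (cat.), MeOH, 0 °C
Reagents that add atoms: chlorotrimethylsilane C[Si](C)(C)Cl (silyl group of 3 only)
Why: Catalytic asymmetric Nozaki–Hiyama–Kishi 2-haloallylation: Co/Cr activate only the allylic C–Br bond of 2, the vinylic bromide stays, and the allylchromium(III) adds 1,2 to the enal through a closed transition state. C9 is set by the chromium ligand (Si-face delivery gives S); Mn/Me3SiCl turn the catalyst over and the labile ether 3 is methanolysed in the same flask.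

Step 2
Reactants: 4 (4S)-2-bromo-6-methylhepta-1,5-dien-4-ol
Product: 5 [(4S)-2-bromo-6-methylhepta-1,5-dien-4-yl]oxy(tert-butyl)dimethylsilane
Conditions: TBSCl, imidazole, DMF, rt
Reagents that add atoms: tert-butyldimethylsilyl chloride CC(C)(C)[Si](C)(C)Cl
Why: Standard silylation of a secondary alcohol. TBS is chosen because it withstands t-BuLi without 1,4-O→C silyl migration at −78 °C in ether and later deactivates and screens C10=C11.

Step 3
Reactants: 6 4-methylpent-4-enoic acid
Product: 8 N-methoxy-N,4-dimethylpent-4-enamide, via acyl imidazole 7 (not isolated)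
Conditions: CDI, CH2Cl2, rt; then MeNHOMe·HCl, rt
Reagents that add atoms: N,O-dimethylhydroxylamine hydrochloride CNOC.Cl; 1,1'-carbonyldiimidazole O=C(n1ccnc1)n1ccnc1 (imidazolyl group of 7 only)
Why: Weinreb amide synthesis by acyl imidazole formation and aminolysis; no stereocentre is involved and the 1,1-disubstituted olefin is inert.

Step 4
Reactants: 5 silyl ether of step 2; 8 N-methoxy-N,4-dimethylpent-4-enamide
Product: 10 (8S)-8-(tert-butyldimethylsilyloxy)-2,10-dimethyl-6-methylideneundeca-1,9-dien-5-one, via vinyllithium 9 (not isolated)
Conditions: t-BuLi (2.1 equiv), Et2O, −78 °C; then 8, −78 to −20 °C; aq NH4Cl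
Reagents that add atoms: tert-butyllithium [Li]C(C)(C)C (lithium of 9 only)
Why: Bromine–lithium exchange of a 2-bromoalkene and acylation with a Weinreb amide forms C1–C7; the chelated tetrahedral adduct prevents a second addition. C9 is untouched, and the α-branched enone is used promptly because it is a good Michael acceptor.

Step 5
Reactants: 10 enone of step 4
Product: 11 (5R,8S)-8-(tert-butyldimethylsilyloxy)-2,10-dimethyl-6-methylidene-5-(prop-2-en-1-yl)undeca-1,9-dien-5-ol
Conditions: 2-allyl-1,3,2-dioxaborinane (1.5 equiv), 3,3'-Br2-BINOL (5 mol %), t-BuOH (2 equiv), toluene, rt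
Reagents that add atoms: 2-allyl-1,3,2-dioxaborinane C=CCB1OCCCO1
Why: Chiral-diol-catalysed asymmetric allylboration of a ketone through a closed six-membered transition state on the BINOL-bound boron; the conditions are neutral, so the enone is not attacked at its methylene. C1 is set by the catalyst (Re-face addition gives R), which has to tell a branched sp2 group from a primary alkyl chain; the remote C9 centre should not interfere.

Step 6
Reactants: 11 trienol of step 5
Product: 12 (1R)-1-[(4S)-4-(tert-butyldimethylsilyloxy)-6-methylhepta-1,5-dien-2-yl]-4-methylcyclohex-3-en-1-ol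
Conditions: Grubbs second-generation catalyst (3 mol %), CH2Cl2 (5 mM), 40 °C
Reagents that add atoms: none
Why: Ring-closing metathesis: the carbene loads on the monosubstituted allyl terminus and closes on the 1,1-disubstituted C4 olefin to the six-membered trisubstituted cyclohexene. Closure on C7=CH2 would give a cyclobutene and closure on C10=C11 a cycloheptene, both slower. The C1 configuration is carried over unchanged and now defines on which side of the ring the olefin lies.

Step 7
Reactants: 12 cyclohexenol of step 6
Product: 13 triethylsilyl ether of 12 [(1R)-1-(triethylsilyloxy)-1-[(4S)-4-(tert-butyldimethylsilyloxy)-6-methylhepta-1,5-dien-2-yl]-4-methylcyclohex-3-ene]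
Conditions: TESOTf, 2,6-lutidine, CH2Cl2, −78 to 0 °C
Reagents that add atoms: triethylsilyl trifluoromethanesulfonate CC[Si](CC)(CC)OS(=O)(=O)C(F)(F)F
Why: Silyl triflate silylation of a hindered tertiary alcohol. The crowded C1–OSiEt3 can no longer attack C4 across the ring and raises the strain of the diaxial adduct of step 8.

Step 8
Reactants: 13 bis-silyl ether of step 7
Product: 15 (1R,3S,4S)-4-bromo-3-chloro-4-methyl-1-(triethylsilyloxy)-1-[(4S)-4-(tert-butyldimethylsilyloxy)-6-methylhepta-1,5-dien-2-yl]cyclohexane (Br/Cl trans-diequatorial), via diaxial bromochloride 14 (not isolated)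
Conditions: NBS, Me3SiCl (BrCl in situ, 1.0 equiv), CH2Cl2, −78 °C; aq NaHCO3/Na2S2O3 wash, solvent exchange; MeNO2, 2,6-di-tert-butyl-4-methylpyridine (10 mol %), 80 °C
Reagents that add atoms: N-bromosuccinimide O=C1CCC(=O)N1Br; chlorotrimethylsilane C[Si](C)(C)Cl
Why: BrCl should attack only the ring olefin, since C10=C11 is deactivated and screened by the allylic OTBS group and C7=CH2 is 1,1-disubstituted and neopentyl to C1. In the half-chair with the side chain equatorial, bromonium formation is reversible and chloride opens it at the tertiary C4 along the axial line; only the bromonium on the face of the C1–O bond satisfies both the Markovnikov and the Fürst–Plattner (diaxial) rule, so C1 controls both new centres and 14 (3R,4R; C3–Br and C4–Cl axial, CH3 equatorial) should prevail. On heating, 14 should undergo the type-I dyotropic diaxial→diequatorial rearrangement: the antiperiplanar C3–Br and C4–Cl bonds exchange carbons through a doubly bridged, ion-pair-like transition state, each halogen staying on its own face and both carbons inverting. This turns (3R,4R) into (3S,4S), with Cl on C3 cis to the side chain, Br on C4 cis to the C1 oxygen and the methyl axial, an arrangement no direct anti addition on this chair can give. The closest known reaction type is the thermal mutarotation of steroidal 5α,6β- and 2β,3α-dihalides and of trans-diaxial 4-tert-butylcyclohexane dihalides. The driving force is the syn-diaxial C1–OSi/C3–Br contact with parallel dipoles plus a third axial heteroatom in 14, against only CH3 and OSi axial on opposite faces in 15, and the polar solvent favours the gauche dihalide. The tertiary C4–Cl bond with an antiperiplanar bromine lowers the barrier, and the hindered pyridine takes up traces of HX so that elimination and silyl loss are not autocatalysed. No ring is closed.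

Step 9
Reactants: 15 diequatorial bromochloride of step 8
Product: 16 (1R,3S,4S)-4-bromo-3-chloro-1-[(4S)-4-hydroxy-6-methylhepta-1,5-dien-2-yl]-4-methylcyclohexan-1-ol (target)
Conditions: HF·pyridine, pyridine, THF, 0 °C to rt
Reagents that add atoms: none
Why: Buffered fluoride cleavage of both silyl ethers, with no base that could cause E2 at C4 and acidity too low to ionise the allylic C9–O bond. C4–Br is cis to C1–OH, so transannular displacement is geometrically impossible, and no stereocentre is touched.

## Compound list

1 | 3-methylbut-2-enal | CC(C)=CC=O | starting material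
2 | 2,3-dibromoprop-1-ene | C=C(Br)CBr | starting material
3 | [(4S)-2-bromo-6-methylhepta-1,5-dien-4-yl]oxy(trimethyl)silane | C=C(Br)C[C@H](O[Si](C)(C)C)C=C(C)C | intermediate
4 | (4S)-2-bromo-6-methylhepta-1,5-dien-4-ol | C=C(Br)C[C@H](O)C=C(C)C | intermediate
5 | [(4S)-2-bromo-6-methylhepta-1,5-dien-4-yl]oxy(tert-butyl)dimethylsilane | C=C(Br)C[C@H](O[Si](C)(C)C(C)(C)C)C=C(C)C | intermediate
6 | 4-methylpent-4-enoic acid | C=C(C)CCC(=O)O | starting material
7 | 1-(imidazol-1-yl)-4-methylpent-4-en-1-one | C=C(C)CCC(=O)n1ccnc1 | intermediate
8 | N-methoxy-N,4-dimethylpent-4-enamide | C=C(C)CCC(=O)N(C)OC | intermediate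
9 | [(4S)-4-(tert-butyldimethylsilyloxy)-6-methylhepta-1,5-dien-2-yl]lithium | [Li]C(=C)C[C@H](O[Si](C)(C)C(C)(C)C)C=C(C)C | intermediate
10 | (8S)-8-(tert-butyldimethylsilyloxy)-2,10-dimethyl-6-methylideneundeca-1,9-dien-5-one | C=C(C[C@H](O[Si](C)(C)C(C)(C)C)C=C(C)C)C(=O)CCC(C)=C | intermediate
11 | (5R,8S)-8-(tert-butyldimethylsilyloxy)-2,10-dimethyl-6-methylidene-5-(prop-2-en-1-yl)undeca-1,9-dien-5-ol | C=C(C[C@H](O[Si](C)(C)C(C)(C)C)C=C(C)C)[C@@](O)(CCC(C)=C)CC=C | intermediate
12 | (1R)-1-[(4S)-4-(tert-butyldimethylsilyloxy)-6-methylhepta-1,5-dien-2-yl]-4-methylcyclohex-3-en-1-ol | C=C(C[C@H](O[Si](C)(C)C(C)(C)C)C=C(C)C)[C@@]1(O)CCC(C)=CC1 | intermediate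
13 | triethylsilyl ether of 12 | C=C(C[C@H](O[Si](C)(C)C(C)(C)C)C=C(C)C)[C@@]1(O[Si](CC)(CC)CC)CCC(C)=CC1 | intermediate
14 | (1R,3R,4R)-3-bromo-4-chloro-4-methyl analogue, Br and Cl trans-diaxial, Br cis to OSiEt3 | C=C(C[C@H](O[Si](C)(C)C(C)(C)C)C=C(C)C)[C@@]1(O[Si](CC)(CC)CC)CC[C@@](C)(Cl)[C@H](Br)C1 | intermediate
15 | (1R,3S,4S)-4-bromo-3-chloro-4-methyl bis-silyl ether, Br and Cl trans-diequatorial | C=C(C[C@H](O[Si](C)(C)C(C)(C)C)C=C(C)C)[C@@]1(O[Si](CC)(CC)CC)CC[C@](C)(Br)[C@@H](Cl)C1 | intermediate
16 | (1R,3S,4S)-4-bromo-3-chloro-1-[(4S)-4-hydroxy-6-methylhepta-1,5-dien-2-yl]-4-methylcyclohexan-1-ol | C=C(C[C@H](O)C=C(C)C)[C@@]1(O)CC[C@](C)(Br)[C@@H](Cl)C1 | target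

## Step count and least certain steps

Total: 9 steps. Longest linear sequence: 8 steps (1, 2, 4, 5, 6, 7, 8, 9).

**Step 8 (key step).**
- *Risk:* The interchange most likely stops at an equilibrium mixture, or is overtaken by loss of hydrogen halide on long heating. The axial methyl of the product and the intrinsic preference of chlorine for the tertiary carbon offset part of the strain that is released. A lesser risk is attack of BrCl on the other ring face or on C10=C11.
- *Fallback:* The thermodynamic funnel is replaced by a sort-and-recycle loop. Heating is stopped early and the crude mixture of 14 and 15 is treated with NaI in acetone. Iodide-induced 1,2-elimination needs antiperiplanar C–Br and C–Cl bonds, which only the diaxial 14 offers. Compound 14 is therefore returned to olefin 13, while 15, whose halogens are gauche in its only accessible chair, is left untouched.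
- *Route:* The fallback sets out from 14 and comes back at 13, which is resubmitted to step 8. Compound 15 stays on the route. No new compound is made (F0).

**Step 5.**
- *Risk:* Poor facial discrimination or slow addition is most likely, because the pseudo-axial ketone substituent is a chain and not a methyl group, and the enone is α-branched.
- *Fallback:* C1 is defined by the position of the ring double bond instead of by carbonyl-face selection.
  1. Vinyllithium 9 is added to commercial 1,4-dioxaspiro[4.5]decan-8-one to give the ketal alcohol F1, in which C1 is not yet stereogenic.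
  2. PPTS in wet acetone gives the hydroxy ketone F2, and TESOTf/2,6-lutidine gives the silyloxy ketone F3.
  3. Enantioselective deprotonation with lithium bis(1-phenylethyl)amide/LiCl (THF, −100 °C) and trapping with N-(5-chloropyridin-2-yl)triflimide gives the enol triflate F4.
  4. Iron-catalysed coupling with MeMgBr gives 13.
- *Route:* The fallback sets out from 9 and comes back at 13.

**Step 1.**
- *Risk:* Insufficient enantioselectivity with a small, conjugated aldehyde is most likely, since the ligand pocket was shaped for saturated aldehydes.
- *Fallback:* C9 is set by reduction instead of by C–C bond formation. An indium-mediated Barbier reaction of 1 and 2 (THF/H2O) gives the racemic alcohol F5. MnO2 oxidises it to the dienone F6. Corey–Bakshi–Shibata reduction (catecholborane, −78 °C), with the alkenyl group as the large substituent, gives 4.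
- *Route:* The fallback sets out from 1 and 2 and comes back at 4.

**Step 9.**
- *Risk:* The secondary allylic TBS ether may cleave slowly, so that prolonged exposure allows ionisation at C9 or loss of HBr.
- *Fallback:* The hard deprotection is moved ahead of the halogenation, where fluoride and base are harmless.
  1. Treatment of 12 with TBAF gives the triene diol F7.
  2. TESOTf/2,6-lutidine gives the bis(triethylsilyl) ether F8.
  3. The conditions of step 8 give the diaxial adduct F9 and then the diequatorial bromochloride F10.
  4. AcOH/THF/H2O at rt cleaves both triethylsilyl ethers to 16.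
- *Route:* The fallback sets out from 12 and comes back at 16.

## Further compounds

F0 | step 8 | none | none
F1 | step 5 | 8-[(4S)-4-(tert-butyldimethylsilyloxy)-6-methylhepta-1,5-dien-2-yl]-1,4-dioxaspiro[4.5]decan-8-ol | C=C(C[C@H](O[Si](C)(C)C(C)(C)C)C=C(C)C)C1(O)CCC2(CC1)OCCO2
F2 | step 5 | 4-hydroxy-4-[(4S)-4-(tert-butyldimethylsilyloxy)-6-methylhepta-1,5-dien-2-yl]cyclohexan-1-one | C=C(C[C@H](O[Si](C)(C)C(C)(C)C)C=C(C)C)C1(O)CCC(=O)CC1
F3 | step 5 | 4-(triethylsilyloxy)-4-[(4S)-4-(tert-butyldimethylsilyloxy)-6-methylhepta-1,5-dien-2-yl]cyclohexan-1-one | C=C(C[C@H](O[Si](C)(C)C(C)(C)C)C=C(C)C)C1(O[Si](CC)(CC)CC)CCC(=O)CC1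
F4 | step 5 | (4R)-4-(triethylsilyloxy)-4-[(4S)-4-(tert-butyldimethylsilyloxy)-6-methylhepta-1,5-dien-2-yl]cyclohex-1-en-1-yl trifluoromethanesulfonate | C=C(C[C@H](O[Si](C)(C)C(C)(C)C)C=C(C)C)[C@@]1(O[Si](CC)(CC)CC)CCC(OS(=O)(=O)C(F)(F)F)=CC1
F5 | step 1 | rac-2-bromo-6-methylhepta-1,5-dien-4-ol | C=C(Br)CC(O)C=C(C)C
F6 | step 1 | 2-bromo-6-methylhepta-1,5-dien-4-one | C=C(Br)CC(=O)C=C(C)C
F7 | step 9 | (1R)-1-[(4S)-4-hydroxy-6-methylhepta-1,5-dien-2-yl]-4-methylcyclohex-3-en-1-ol | C=C(C[C@H](O)C=C(C)C)[C@@]1(O)CCC(C)=CC1
F8 | step 9 | bis(triethylsilyl) ether of F7 | C=C(C[C@H](O[Si](CC)(CC)CC)C=C(C)C)[C@@]1(O[Si](CC)(CC)CC)CCC(C)=CC1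
F9 | step 9 | (1R,3R,4R)-3-bromo-4-chloro-4-methyl bis(triethylsilyl) ether, halogens trans-diaxial | C=C(C[C@H](O[Si](CC)(CC)CC)C=C(C)C)[C@@]1(O[Si](CC)(CC)CC)CC[C@@](C)(Cl)[C@H](Br)C1
F10 | step 9 | (1R,3S,4S)-4-bromo-3-chloro-4-methyl bis(triethylsilyl) ether, halogens trans-diequatorial | C=C(C[C@H](O[Si](CC)(CC)CC)C=C(C)C)[C@@]1(O[Si](CC)(CC)CC)CC[C@](C)(Br)[C@@H](Cl)C1
A1 | alternative 1 | (3S,4S)-4-bromo-3-chloro-4-methylcyclohexan-1-one | O=C1CC[C@](C)(Br)[C@@H](Cl)C1
A2 | alternative 1 | (1R,3S,4S)-4-bromo-3-chloro-1-[(4S)-4-(tert-butyldimethylsilyloxy)-6-methylhepta-1,5-dien-2-yl]-4-methylcyclohexan-1-ol | C=C(C[C@H](O[Si](C)(C)C(C)(C)C)C=C(C)C)[C@@]1(O)CC[C@](C)(Br)[C@@H](Cl)C1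
A3 | alternative 2 | C3,C4-epoxide of 12 with the epoxide oxygen cis to C1–OH | C=C(C[C@H](O[Si](C)(C)C(C)(C)C)C=C(C)C)[C@@]1(O)CC[C@]2(C)O[C@@H]2C1
A4 | alternative 2 | chlorohydrin with C3–Cl cis to the side chain and C4–OH cis to C1–OH | C=C(C[C@H](O[Si](C)(C)C(C)(C)C)C=C(C)C)[C@@]1(O)CC[C@](C)(O)[C@@H](Cl)C1
A5 | alternative 3 | pinacol 2-[(1R,3S,4S)-4-bromo-3-chloro-4-methyl-1-(triethylsilyloxy)cyclohexyl]allylboronate | C=C(CB1OC(C)(C)C(C)(C)O1)[C@@]2(O[Si](CC)(CC)CC)CC[C@](C)(Br)[C@@H](Cl)C2
A6 | alternative 3 | C1-O-triethylsilyl ether of 16 | C=C(C[C@H](O)C=C(C)C)[C@@]1(O[Si](CC)(CC)CC)CC[C@](C)(Br)[C@@H](Cl)C1
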